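**Retrosynthetic overview**
1. Ring C (O1–C2–C3–C4–C4a–C8a) is cut at two bonds at once, C4–C4a and O1–C2. Ring A becomes free phloroglucinol: its three equivalent C–H/OH pairs map onto C4a and C8a–O1, and the 5-OH and 7-OH stay in place unprotected.
2. The three-carbon partner C2–C3(OMe)–C4, carrying ring B, is an α-methoxy aroylketene stored as its β-ketoester. The union is a formal [3+3] annulation on an unfunctionalised arene C–H.
3. The C5'–CH2 bond of the prenyl group, ortho to 4'-OH on ring B, is cut as an aromatic Claisen rearrangement. The five carbons sit on O4' as a 1,1-dimethylallyl ether, which masks the para phenol while C2–C3 is made and moves to C5' in the same heating that builds ring C.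
4. C2–C3 comes from a crossed Claisen condensation of methyl methoxyacetate (supplies C3, its OMe and C4) with O4-etherified methyl protocatechuate.
5. Ring order: B and A are bought, and C is the only ring made, closed last. No classical protecting group is used.

Key step: step 4

Remark: the target has no stereocentre and its only acyclic alkene carries two identical methyl groups. It is therefore achiral, and "single enantiomer" places no demand on the route.

**Step 1**
Reactants: 1 methyl 3,4-dihydroxybenzoate; 2 3-chloro-3-methylbut-1-yne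
Product: 3 methyl 3-hydroxy-4-[(2-methylbut-3-yn-2-yl)oxy]benzoate
Conditions: 2 (1.05 equiv), DBU (1.1 equiv), CuCl2·2H2O (1 mol %), MeCN, Ar, −5 to 0 °C
Reagents that add atoms: 3-chloro-3-methylbut-1-yne (= 2), C#CC(C)(C)Cl
Why: Copper-catalysed propargylic etherification of a phenol (substitution of a tertiary propargylic chloride via a copper allenylidene) should take place on O4 only, because the 4-OH para to the ester is much the more acidic and one equivalent of base at 0 °C forms only that phenoxide, leaving none for a second alkylation or for addition of O3 to the alkyne.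

**Step 2**
Reactants: 3 methyl 3-hydroxy-4-[(2-methylbut-3-yn-2-yl)oxy]benzoate
Product: 4 methyl 3-hydroxy-4-[(2-methylbut-3-en-2-yl)oxy]benzoate
Conditions: H2 (1 atm), Lindlar catalyst, quinoline, EtOAc, rt, stopped after one equivalent of H2
Reagents that add atoms: none
Why: Lindlar semihydrogenation stops a terminal alkyne at the vinyl stage, and the ester, the phenol and the tertiary aryl ether are inert to poisoned palladium at room temperature.

**Step 3**
Reactants: 4 methyl 3-hydroxy-4-[(2-methylbut-3-en-2-yl)oxy]benzoate; 5 methyl methoxyacetate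
Product: 6 methyl 3-{3-hydroxy-4-[(2-methylbut-3-en-2-yl)oxy]phenyl}-2-methoxy-3-oxopropanoate (racemic at C2)
Conditions: 5 (2.5 equiv), LDA (4 equiv), THF, −78 °C; then 4, −78 to 0 °C; AcOH quench at −78 °C
Reagents that add atoms: methyl methoxyacetate (= 5), COCC(=O)OC
Why: In this crossed Claisen condensation the fully preformed lithium enolate of 5 meets only the non-enolisable benzoate, whose 3-phenoxide is meta and does not deactivate the ester while O4 is masked as the ether, and deprotonation of the β-ketoester drives the reaction; the new C2 centre is racemic, labile and erased in step 4.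

**Step 4**
Reactants: 6 methyl 3-{3-hydroxy-4-[(2-methylbut-3-en-2-yl)oxy]phenyl}-2-methoxy-3-oxopropanoate; 7 phloroglucinol (anhydrous)
Product: 11 uralenol-3-methylether, via prenylcatechol ketoester 8 (not isolated), via acylketene 9 (not isolated), via diketone 10 (not isolated)
Conditions: 6, minimum Ph2O, base-washed vessel, Ar, 150 °C, 1 h; then 7 (3 equiv), 240 °C (microwave or metal bath, open to an Ar sweep to remove MeOH/H2O), 10–20 min
Reagents that add atoms: phloroglucinol (= 7), Oc1cc(O)cc(O)c1
Why: The first stage is an aromatic Claisen rearrangement, in which the 1,1-dimethylallyl ether on O4' undergoes a [3,3] shift through its CH2 terminus to the only free ortho carbon C5' (a shift to the OH-bearing C3' cannot rearomatise and is reversible) and tautomerises to the 5'-prenylcatechol 8. The second stage is the neutral thermal condensation of phloroglucinol with an aroylacetic ester (Mentzer chromone synthesis, the closest known reaction type): 8 loses MeOH through its enol to give acylketene 9, which acylates phloroglucinol reversibly on oxygen and then irreversibly on carbon (thermal Fries-type O-to-C shift), forming C4–C4a in 10. Ring C closes by 6-exo-trig attack of an ortho OH of ring A on the aroyl carbonyl carbon C2 followed by loss of water, which forms O1–C2 and makes the aromatic 4-pyranone the thermodynamic sink. No stereocentre is created, and the labile C2 centre of the ketoester becomes the sp2 carbon C3. Site selectivity on ring A is not an issue because all C–H/OH pairs of phloroglucinol are equivalent, the first acylation deactivates the ring and excess 7 suppresses a second annulation, while chromone rather than 4-arylcoumarin formation is secured by the absence of acid, without which the electron-rich aroyl ketone is not attacked by carbon. O-Acylation of the ring B catechol by 9 is reversible because aryl β-ketoesters re-form the ketene, adding 7 only after the Claisen stage keeps its nucleophilic ring away from the ionisable tertiary ether, and short heating under argon with removal of MeOH and water limits chroman formation and hydrolytic decarboxylation.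

**Compound list**
1 | methyl 3,4-dihydroxybenzoate | COC(=O)c1ccc(O)c(O)c1 | starting material
2 | 3-chloro-3-methylbut-1-yne | C#CC(C)(C)Cl | starting material
3 | methyl 3-hydroxy-4-[(2-methylbut-3-yn-2-yl)oxy]benzoate | COC(=O)c1ccc(OC(C)(C)C#C)c(O)c1 | intermediate
4 | methyl 3-hydroxy-4-[(2-methylbut-3-en-2-yl)oxy]benzoate | COC(=O)c1ccc(OC(C)(C)C=C)c(O)c1 | intermediate
5 | methyl methoxyacetate | COCC(=O)OC | starting material
6 | methyl 3-{3-hydroxy-4-[(2-methylbut-3-en-2-yl)oxy]phenyl}-2-methoxy-3-oxopropanoate (racemic) | COC(=O)C(OC)C(=O)c1ccc(OC(C)(C)C=C)c(O)c1 | intermediate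
7 | phloroglucinol (benzene-1,3,5-triol) | Oc1cc(O)cc(O)c1 | starting material
8 | methyl 3-[3,4-dihydroxy-5-(3-methylbut-2-en-1-yl)phenyl]-2-methoxy-3-oxopropanoate (racemic, formed in the flask) | COC(=O)C(OC)C(=O)c1cc(O)c(O)c(CC=C(C)C)c1 | intermediate
9 | 2-[3,4-dihydroxy-5-(3-methylbut-2-en-1-yl)benzoyl]-2-methoxyethen-1-one, the α-methoxy aroylketene (formed in the flask) | O=C=C(OC)C(=O)c1cc(O)c(O)c(CC=C(C)C)c1 | intermediate
10 | 1-[3,4-dihydroxy-5-(3-methylbut-2-en-1-yl)phenyl]-2-methoxy-3-(2,4,6-trihydroxyphenyl)propane-1,3-dione (racemic, formed in the flask) | COC(C(=O)c1cc(O)c(O)c(CC=C(C)C)c1)C(=O)c1c(O)cc(O)cc1O | intermediate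
11 | uralenol-3-methylether, 2-[3,4-dihydroxy-5-(3-methylbut-2-en-1-yl)phenyl]-5,7-dihydroxy-3-methoxy-4H-chromen-4-one | COc1c(-c2cc(O)c(O)c(CC=C(C)C)c2)oc2cc(O)cc(O)c2c1=O | target

**Total step count:** 4
**Longest linear sequence:** 4 steps (1 → 3 → 4 → 6 → 11)

**Steps most likely to fail**

**1. Step 4.** Several processes could defeat it:
- The tertiary allyl ether may ionise and lose or transfer its C5 unit before the [3,3] shift.
- The O-to-C acyl migration on phloroglucinol may be slow for an α-alkoxy acylketene.
- Released water may hydrolyse and decarboxylate the ketoester.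
- The 4'-OH may add to the prenyl alkene at 240 °C.

The fallback gives up the C4–C4a/O1–C2 annulation for a Baker–Venkataraman construction, which forms C2–C3 instead. It sets out from 7 and 4 and comes back at 11.

For the ring A piece, phloroglucinol 7 is C-acylated with methoxyacetonitrile (Hoesch reaction: ZnCl2, HCl, Et2O, then hot water) to 2-methoxy-1-(2,4,6-trihydroxyphenyl)ethan-1-one F1. Two of its three phenols are then capped and one carbonyl-chelated ortho OH stays free (MOMCl, iPr2NEt, CH2Cl2, 0 °C), giving 1-[2-hydroxy-4,6-bis(methoxymethoxy)phenyl]-2-methoxyethan-1-one F2.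

For the ring B piece, 4 is rearranged on its own (PhNEt2, 150 °C) to methyl 3,4-dihydroxy-5-(3-methylbut-2-en-1-yl)benzoate F3. This is protected (MOMCl, iPr2NEt) as methyl 3,4-bis(methoxymethoxy)-5-(3-methylbut-2-en-1-yl)benzoate F4 and saponified (LiOH, THF/MeOH/H2O) to 3,4-bis(methoxymethoxy)-5-(3-methylbut-2-en-1-yl)benzoic acid F5.

EDC/DMAP esterification of F2 with F5 gives 2-(methoxyacetyl)-3,5-bis(methoxymethoxy)phenyl 3,4-bis(methoxymethoxy)-5-(3-methylbut-2-en-1-yl)benzoate F6. LiHMDS (THF, −20 °C) triggers the O-to-C acyl transfer to 1-[3,4-bis(methoxymethoxy)-5-(3-methylbut-2-en-1-yl)phenyl]-3-[2-hydroxy-4,6-bis(methoxymethoxy)phenyl]-2-methoxypropane-1,3-dione F7. Dilute HCl in MeOH (40 °C) then effects cyclodehydration and removal of the four MOM groups to give 11.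

**2. Step 3.** Acyl substitution at the electron-rich benzoate may be so slow that the methoxyacetate enolate decomposes or self-condenses on warming, and the product may suffer retro-Claisen cleavage on work-up.

The fallback makes the C2–C3 bond at the aldehyde oxidation level, by aldol addition followed by oxidation. It sets out from 4 and comes back at 6.
- Compound 4 is reduced (DIBAL-H, CH2Cl2, −78 to 0 °C) to 5-(hydroxymethyl)-2-[(2-methylbut-3-en-2-yl)oxy]phenol F8.
- F8 is oxidised (activated MnO2, CH2Cl2) to 3-hydroxy-4-[(2-methylbut-3-en-2-yl)oxy]benzaldehyde F9.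
- The lithium enolate of 5 (LDA, THF, −78 °C, one extra equivalent for the phenol) adds to F9. This gives methyl 3-hydroxy-3-{3-hydroxy-4-[(2-methylbut-3-en-2-yl)oxy]phenyl}-2-methoxypropanoate F10 as an inconsequential mixture of racemic diastereomers.
- The para-alkoxy-activated benzylic alcohol of F10 is oxidised with DDQ (dioxane, rt) to 6.

**3. Step 1.** Site selectivity between O4 and O3 may erode, double alkylation may occur, or the neighbouring free phenoxide may add to the alkyne.

The fallback differentiates the two oxygens beforehand with a temporary acyl group. It sets out from 1 and comes back at 4.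
- Compound 1 is peracetylated (Ac2O, pyridine) to methyl 3,4-diacetoxybenzoate F11.
- The more activated 4-acetate, whose phenoxide is stabilised by the para ester, is removed by aminolysis (pyrrolidine, 1 equiv, MeCN, 0 °C) to give methyl 3-acetoxy-4-hydroxybenzoate F12.
- Etherification with 2 under the conditions of step 1 gives methyl 3-acetoxy-4-[(2-methylbut-3-yn-2-yl)oxy]benzoate F13.
- Lindlar semihydrogenation gives methyl 3-acetoxy-4-[(2-methylbut-3-en-2-yl)oxy]benzoate F14, so that no free phenoxide ever faces the alkyne.
- Catalytic K2CO3 in MeOH (0 °C) releases 4.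

**Further compounds**
F1 | step 4 | 2-methoxy-1-(2,4,6-trihydroxyphenyl)ethan-1-one | COCC(=O)c1c(O)cc(O)cc1O
F2 | step 4 | 1-[2-hydroxy-4,6-bis(methoxymethoxy)phenyl]-2-methoxyethan-1-one | COCC(=O)c1c(O)cc(OCOC)cc1OCOC
F3 | step 4 | methyl 3,4-dihydroxy-5-(3-methylbut-2-en-1-yl)benzoate | COC(=O)c1cc(O)c(O)c(CC=C(C)C)c1
F4 | step 4 | methyl 3,4-bis(methoxymethoxy)-5-(3-methylbut-2-en-1-yl)benzoate | COC(=O)c1cc(OCOC)c(OCOC)c(CC=C(C)C)c1
F5 | step 4 | 3,4-bis(methoxymethoxy)-5-(3-methylbut-2-en-1-yl)benzoic acid | OC(=O)c1cc(OCOC)c(OCOC)c(CC=C(C)C)c1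
F6 | step 4 | 2-(methoxyacetyl)-3,5-bis(methoxymethoxy)phenyl 3,4-bis(methoxymethoxy)-5-(3-methylbut-2-en-1-yl)benzoate | COCC(=O)c1c(OC(=O)c2cc(OCOC)c(OCOC)c(CC=C(C)C)c2)cc(OCOC)cc1OCOC
F7 | step 4 | 1-[3,4-bis(methoxymethoxy)-5-(3-methylbut-2-en-1-yl)phenyl]-3-[2-hydroxy-4,6-bis(methoxymethoxy)phenyl]-2-methoxypropane-1,3-dione (racemic) | COC(C(=O)c1cc(OCOC)c(OCOC)c(CC=C(C)C)c1)C(=O)c1c(O)cc(OCOC)cc1OCOC
F8 | step 3 | 5-(hydroxymethyl)-2-[(2-methylbut-3-en-2-yl)oxy]phenol | OCc1ccc(OC(C)(C)C=C)c(O)c1
F9 | step 3 | 3-hydroxy-4-[(2-methylbut-3-en-2-yl)oxy]benzaldehyde | O=Cc1ccc(OC(C)(C)C=C)c(O)c1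
F10 | step 3 | methyl 3-hydroxy-3-{3-hydroxy-4-[(2-methylbut-3-en-2-yl)oxy]phenyl}-2-methoxypropanoate (mixture of racemic diastereomers) | COC(=O)C(OC)C(O)c1ccc(OC(C)(C)C=C)c(O)c1
F11 | step 1 | methyl 3,4-diacetoxybenzoate | COC(=O)c1ccc(OC(C)=O)c(OC(C)=O)c1
F12 | step 1 | methyl 3-acetoxy-4-hydroxybenzoate | COC(=O)c1ccc(O)c(OC(C)=O)c1
F13 | step 1 | methyl 3-acetoxy-4-[(2-methylbut-3-yn-2-yl)oxy]benzoate | COC(=O)c1ccc(OC(C)(C)C#C)c(OC(C)=O)c1
F14 | step 1 | methyl 3-acetoxy-4-[(2-methylbut-3-en-2-yl)oxy]benzoate | COC(=O)c1ccc(OC(C)(C)C=C)c(OC(C)=O)c1
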